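Watch the enzyme, not the feed.

all flasks: free enzyme 2.7 µM

|  | starting material | second substrate | remark | time |
|---|---|---|---|---|
| zeta | 0.076 M | 0.114 M | run made earlier |  |
| theta | 0.076 M | 0.076 M | run made earlier |  |
| beta | 0.076 M | 0.17 M | run made earlier |  |
| gamma | 0.15 M | 0.114 M | run made earlier |  |
| Wednesday's | 0.076 M | 0.114 M | everything together at the start | 6.0 h |
| Monday's | 0.076 M | 0.114 M (fed, over 5.0 h) | all else is in the flask from the start; the feed brings no volume worth counting | 6.0 h |
| Thursday's | 0.076 M (fed, over 5.0 h) | 0.114 M | all else is in the flask from the start; the feed brings no volume worth counting | 6.0 h |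

- zeta (time / h: isomer of the product / %, target / %): 0.500: 1, 14; 0.667: 4, 15; 1.00: 1, 20; 1.50: 8, 26; 2.50: 20, 28; 4.00: 25, 34; 6.00: 36, 33
- theta (time / h: isomer of the product / %, target / %): 0.500: 3, 11; 0.833: 0, 16; 1.33: 5, 20; 2.00: 10, 19; 3.00: 11, 21; 5.00: 26, 23; 8.00: 34, 23
- beta (time / h: isomer of the product / %, target / %): 0.417: 4, 9; 1.00: 7, 26; 2.00: 15, 33; 3.00: 27, 41; 4.00: 36, 42; 6.00: 49, 43; 8.00: 57, 37
- gamma (time / h: isomer of the product / %, target / %): 0.667: 0, 9; 2.00: 10, 15; 3.00: 10, 18; 5.00: 15, 16; 8.00: 24, 20

(scatter of a reading: 2 percentage points)

- in percentages every species weighs as the starting material in it: one spent catalyst counts as two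
- reactions considered so far: target <-> isomer of the product; second substrate + loaded enzyme <-> second complex; second complex -> free enzyme + target; first complex -> loaded enzyme + first product; starting material + free enzyme <-> first complex; 2 loaded enzyme -> spent catalyst

* which flask leads in amount of isomer of the product, in percent of the starting material charged ("all alike" within 1.5 percentage points) (Wednesday's / Monday's / Thursday's / all alike)
* how much isomer of the product is there at the end, in percent of the starting material charged: Wednesday's
* how much isomer of the product is there at the end, in percent of the starting material charged: Monday's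
* how much isomer of the product is there at the end, in percent of the starting material charged: Thursday's

1. Read two paces from zeta. Target plus isomer of the product grows by 0.210 h⁻¹ of the charge up to 1.00 h, but by 0.0600 h⁻¹ from 2.50 h to 6.00 h.
2. Let the pace fall as v/(1+t/τ), the form for enzyme lost in pairs, with t the time, v the starting pace and τ the enzyme life. Placing each pace at the middle of its window gives the readings τ = 1.00 h and v = 0.315 h⁻¹.
3. Form N = t_f/τ, the length t_f of the slow addition counted in enzyme lives. Here N = 5.00, so Monday's feed outlasts the enzyme life.
4. Scale pace with second substrate. Beta over zeta at 1.00 h reads 1.57, against charges in the ratio 1.49.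
5. Replace the curves by their means for Monday's: that gives 28.2 % by the end of the feed. For Monday's, integrating the overlap of rising feed and falling pace gives less, 20.2 %, and 25.1 % at 6.0 h.
6. Apply zeta's isomer share at 2.50 h, 41.7 %. My Monday's isomer is 10.5 %. One number may not suffice: τ was read in zeta, where nothing was fed.

The forecast: Wednesday's leads, with 35 %, 12 % and 30 % for Wednesday's, Monday's and Thursday's; of Monday's it says “low second substrate early means little turnover while enzyme still dies”.

    target ⇌ isomer of the product (K = 1.70, k = 0.00670 min⁻¹)
    second substrate + loaded enzyme ⇌ second complex (K = 13.0 M⁻¹, k = 3.40 × 10⁵ M⁻¹ min⁻¹)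
    second complex → free enzyme + target (k = 420 min⁻¹)
    first complex → loaded enzyme + first product (k = 750 min⁻¹)
    starting material + free enzyme ⇌ first complex (K = 11.0 M⁻¹, k = 69000 M⁻¹ min⁻¹)
    2 loaded enzyme → spent catalyst (k = 21000 M⁻¹ min⁻¹)

Wednesday's leads: 38.3 %, 8.08 % and 31.9 % for Wednesday's, Monday's and Thursday's. Monday's holds 17.4 % target plus isomer of the product at 6.0 h, 0.693 of my reckoning, and its spent catalyst at 3.00 h stands at 87.6 % of the catalyst charged, above Wednesday's 55.0 %. Wednesday's leads Thursday's by 6.4 percentage points; with second substrate lowered to 0.0961 M and the rest held, Wednesday's isomer has moved by 5 points. Keep N = 5.00 with the same v and τ: they reckon 39.3 % for Monday's flask left until 10 h, and that flask holds 0.706 of this, 27.8 % target plus isomer of the product.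

The numbers in the tables are simulated from invented constants; noise was put on by code.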